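**Plan**
- Quinone numbering used throughout: C1(=O), C2(OAc), C3(aryl), C4(=O), C5(H), C6(aryl). The enabling feature is that O–C2=C3–C4=O is an enolised cyclic 1,3-diketone (a vinylogous acid). C3–C4 is therefore a retro-Claisen bond between the benzylic carbon of an arylpyruvoyl unit (C3–C2–C1) and a carboxyl carbon (C4). Terphenylquinones are presumed to arise from two arylpyruvates through this type of bond.
- Cuts, in order: acetyl–O and the two O-benzyl groups; C3–C4 (Dieckmann type); the helper bond C2–O–C4 of an enol lactone; C5=C6 (aldol condensation, glyoxylic acid supplying C4–C5); C3–C2 and C6–C1 (two benzyl Grignard additions to an oxalyl unit supplying C1–C2). C3 and C6 are both benzylic α-carbons of the C1/C2 diketone, so the precursor is a symmetrical 1,4-diarylbutane-2,3-dione.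
- Forward order: the chain C3–C2–C1–C6 is made in one step and C5–C4 is added. A transient five-membered pseudo-acid lactone forms, then a six-membered 6-benzylidenepyran-2,5-dione. This temporary ring holds C1 and C4 cis on C5=C6 and activates C4 as an enol ester. Methoxide then turns the heterocycle into the carbocyclic hydroxyquinone, already at the quinone oxidation level.
- Endgame: acetylation of the only free hydroxyl, then hydrogenolysis of the benzyl ethers and re-oxidation.
- Stereochemistry: the target has no stereocentre. Only the cis relation across C5=C6 matters, and the lactone rings enforce it.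

Key step: step 3

Step 1
Reactants: 1 4-(benzyloxy)benzyl chloride (2.3 equiv); 2 N,N'-dimethoxy-N,N'-dimethyloxamide
Product: 5 1,4-bis[4-(benzyloxy)phenyl]butane-2,3-dione, via benzylic Grignard reagent 3 (not isolated), via bis(hemiaminalate) adduct 4 (not isolated)
Conditions: Mg turnings (excess), 2-MeTHF, 0 °C, slow addition of 1; then 2, −40 → 0 °C; cold 1 M HCl
Reagents that add atoms: magnesium, [Mg] (retained only in 3 and 4, not in 5)
Why: Double Weinreb ketone synthesis with a benzylic Grignard reagent: each addition stops at the magnesium-chelated hemiaminalate 4, so neither over-addition nor enolisation can occur before the acidic quench releases the 1,2-diketone, and slow addition of 1 to excess magnesium in 2-MeTHF holds back Wurtz coupling.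

Step 2
Reactants: 5 1,4-bis[4-(benzyloxy)phenyl]butane-2,3-dione; 6 glyoxylic acid monohydrate (1.0 equiv)
Product: 8 (6Z)-4-[4-(benzyloxy)phenyl]-6-[4-(benzyloxy)benzylidene]-2H-pyran-2,5(6H)-dione, via hydroxybutenolide pseudo-acid 7 (not isolated)
Conditions: AcOH, 100 °C; then Ac2O, NaOAc, 100 °C
Reagents that add atoms: none
Why: Aldol condensation of an α-substituted ketone with glyoxylic acid, which is known to end in the 5-hydroxybutenolide pseudo-acid and so places C1 and C4 cis on the new C5=C6 bond, is followed by acetic anhydride-mediated enol lactonisation of the δ-keto acid tautomer through the strongly enolised benzylic C2 ketone, the exocyclic benzylidene bond settling in the less crowded Z form (aryl syn to the ring oxygen) and the racemic hemiketal centre of 7 being lost again.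

Step 3
Reactants: 8 (6Z)-4-[4-(benzyloxy)phenyl]-6-[4-(benzyloxy)benzylidene]-2H-pyran-2,5(6H)-dione
Product: 11 3,6-bis[4-(benzyloxy)phenyl]-2-hydroxy-1,4-benzoquinone, via open-chain Z keto ester enolate 9 (not isolated), via sodium quinonate 10 (not isolated)
Conditions: NaOMe (3 equiv), MeOH–THF, 0 °C → rt, Ar; then 1 M HCl
Reagents that add atoms: sodium methoxide, C[O-].[Na+] (methoxy group retained only in 9, sodium only in 9 and 10)
Why: Methoxide adds to the lactone carbonyl (C4) of 8 and opens the ring to the Z keto ester 9, which sets free exactly the C2-oxido/C3 enolate that is needed; its benzylic carbon C3 attacks the ester carbonyl C4, methoxide leaves, and the cyclohex-5-ene-1,2,4-trione so formed is deprotonated at once to the delocalised quinonate 10, from which acid liberates 11 without any redox step. The closest known reaction type is the alkoxide-induced rearrangement of ylidene enol lactones to cyclic 1,3-diketones (benzylidenephthalide to 2-phenylindane-1,3-dione, 6-benzylidenepyran-2,5-dione fungal pigments to terphenylquinones), in essence a Dieckmann condensation that copies the Claisen-type closure presumed for arylpyruvate-derived terphenylquinones. The carbocycle closes in the 6-(enolendo)-exo-trig mode. No stereocentre is created. The step needs C-acylation rather than O-acylation, six-ring closure rather than Michael closure, and a cis C1/C4 relation: O-acylation merely returns 8 and is reversible, attack of C3 on C5 would be 5-endo-trig, and the Z geometry of C5=C6 is inherited from the lactone ring. Formation of the weakly basic anion 10 is practically irreversible, drains all these equilibria and also shields C5 of the product from methoxide.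

Step 4
Reactants: 11 3,6-bis[4-(benzyloxy)phenyl]-2-hydroxy-1,4-benzoquinone
Product: 12 2-acetoxy-3,6-bis[4-(benzyloxy)phenyl]-1,4-benzoquinone
Conditions: Ac2O, pyridine, CH2Cl2, 0 °C
Reagents that add atoms: acetic anhydride, CC(=O)OC(C)=O
Why: O-Acetylation of the acidic quinone hydroxyl with acetic anhydride and pyridine is standard for hydroxyquinones, and with both phenols masked as benzyl ethers it is the only site that can be acylated.

Step 5
Reactants: 12 2-acetoxy-3,6-bis[4-(benzyloxy)phenyl]-1,4-benzoquinone
Product: 14 neonambiquinone A, via leuco acetate 13 (not isolated)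
Conditions: H2 (1 atm), 10% Pd/C, EtOAc–THF, trace AcOH, rt; filter under Ar; then DDQ (1.0 equiv), 0 °C
Reagents that add atoms: none
Why: Catalytic hydrogenolysis removes both aryl benzyl ethers under neutral conditions while the quinone is reduced to hydroquinone 13, in which the acetate is an ordinary aryl ester, and one equivalent of DDQ then re-oxidises only the 1,4-hydroquinone, which is far more easily oxidised than the isolated phenols, in a non-basic medium that spares the activated acetate.

**Compound list**
1 | 4-(benzyloxy)benzyl chloride | ClCc1ccc(OCc2ccccc2)cc1 | starting material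
2 | N,N'-dimethoxy-N,N'-dimethyloxamide | CON(C)C(=O)C(=O)N(C)OC | starting material
3 | [4-(benzyloxy)benzyl]magnesium chloride | Cl[Mg]Cc1ccc(OCc2ccccc2)cc1 | intermediate
4 | bis(chloromagnesium hemiaminalate) from double addition to 2 (mixture of diastereomers) | CON(C)C(Cc1ccc(OCc2ccccc2)cc1)(O[Mg]Cl)C(Cc1ccc(OCc2ccccc2)cc1)(O[Mg]Cl)N(C)OC | intermediate
5 | 1,4-bis[4-(benzyloxy)phenyl]butane-2,3-dione (drawn as diketone, strongly enolised) | O=C(Cc1ccc(OCc2ccccc2)cc1)C(=O)Cc1ccc(OCc2ccccc2)cc1 | intermediate
6 | glyoxylic acid monohydrate (dihydroxyacetic acid) | OC(O)C(=O)O | starting material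
7 | rac-4-[4-(benzyloxy)phenyl]-5-{[4-(benzyloxy)phenyl]acetyl}-5-hydroxyfuran-2(5H)-one | O=C1C=C(c2ccc(OCc3ccccc3)cc2)C(O)(C(=O)Cc2ccc(OCc3ccccc3)cc2)O1 | intermediate
8 | (6Z)-4-[4-(benzyloxy)phenyl]-6-[4-(benzyloxy)benzylidene]-2H-pyran-2,5(6H)-dione | O=C1C=C(c2ccc(OCc3ccccc3)cc2)C(=O)/C(=C/c2ccc(OCc3ccccc3)cc2)O1 | intermediate
9 | sodium enolate of methyl (2Z)-3,6-bis[4-(benzyloxy)phenyl]-4,5-dioxohex-2-enoate | COC(=O)/C=C(/c1ccc(OCc2ccccc2)cc1)C(=O)/C([O-])=C/c1ccc(OCc2ccccc2)cc1.[Na+] | intermediate
10 | sodium salt of 3,6-bis[4-(benzyloxy)phenyl]-2-hydroxy-1,4-benzoquinone | [O-]C1=C(c2ccc(OCc3ccccc3)cc2)C(=O)C=C(c2ccc(OCc3ccccc3)cc2)C1=O.[Na+] | intermediate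
11 | 3,6-bis[4-(benzyloxy)phenyl]-2-hydroxy-1,4-benzoquinone | OC1=C(c2ccc(OCc3ccccc3)cc2)C(=O)C=C(c2ccc(OCc3ccccc3)cc2)C1=O | intermediate
12 | 2-acetoxy-3,6-bis[4-(benzyloxy)phenyl]-1,4-benzoquinone | CC(=O)OC1=C(c2ccc(OCc3ccccc3)cc2)C(=O)C=C(c2ccc(OCc3ccccc3)cc2)C1=O | intermediate
13 | 2-acetoxy-3,6-bis(4-hydroxyphenyl)benzene-1,4-diol (leuco acetate) | CC(=O)Oc1c(-c2ccc(O)cc2)c(O)cc(-c2ccc(O)cc2)c1O | intermediate
14 | neonambiquinone A | CC(=O)OC1=C(c2ccc(O)cc2)C(=O)C=C(c2ccc(O)cc2)C1=O | target

Total step count: 5
Longest linear sequence: 5 steps (1 → 5 → 8 → 11 → 12 → 14)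

**Steps most likely to fail**

Step 2.
- Risk: the second benzylic position may condense as well. Acetylation of the hemiketal hydroxyl or of the enol may also outrun closure of the six-membered lactone.
- Fallback: the lactone helper is given up. Setting out from 5, a Knoevenagel-type condensation with ethyl glyoxylate (piperidinium acetate cat., toluene, water separator) should give the open-chain ethyl 3,6-bis[4-(benzyloxy)phenyl]-4,5-dioxohex-2-enoate F1 as a mixture of alkene isomers.
- Under NaOMe in MeOH–THF, reversible conjugate addition of methoxide at C5 should interconvert the alkene isomers. Only the Z isomer can undergo the Dieckmann closure, so the mixture is drained and the route is rejoined at 11.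

Step 3.
- Risk: conjugate addition of methoxide to the enone carbons may precede lactone opening, and ring closure may then be followed by aromatising tautomerisation instead of loss of methanol. A benzilic-type rearrangement of the diketone may also intervene.
- Fallback: the same C3–C4 bond is closed one oxidation level lower. Setting out from 5, double deprotonation (LiN(iPr)2, 2.1 equiv, THF, −78 °C) gives the dilithium bis-enolate F2.
- F2 is more nucleophilic than its monoalkylated successor, so it should take up one equivalent of methyl bromoacetate at carbon to give racemic methyl 3,6-bis[4-(benzyloxy)phenyl]-4,5-dioxohexanoate F3.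
- KOtBu in THF at 0 °C then effects the classical δ-keto ester to cyclic 1,3-diketone Claisen closure. Tautomerisation to 3,6-bis[4-(benzyloxy)phenyl]benzene-1,2,4-triol F4 makes it irreversible.
- Oxidation with Ag2O in Et2O–THF returns to the route at 11.

Step 5.
- Risk: the acetyl group may migrate to the neighbouring hydroxyl at the hydroquinone stage. Intermolecular acetyl transfer to the freed phenols is a further risk.
- Fallback: the protecting groups are exchanged before acetylation, so that no reductive step follows it. Setting out from 11, BCl3 and pentamethylbenzene (CH2Cl2, −78 °C) give 2-hydroxy-3,6-bis(4-hydroxyphenyl)-1,4-benzoquinone F5.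
- Exhaustive silylation (TBSCl, imidazole, DMF) gives the tris(tert-butyldimethylsilyl) ether F6.
- The vinylogous silyl ester of F6 is hydrolysed selectively with aqueous citric acid in THF, which gives 3,6-bis[4-(tert-butyldimethylsilyloxy)phenyl]-2-hydroxy-1,4-benzoquinone F7.
- Ac2O and pyridine give 2-acetoxy-3,6-bis[4-(tert-butyldimethylsilyloxy)phenyl]-1,4-benzoquinone F8.
- HF·pyridine (THF, 0 °C) removes the aryl silyl ethers in an acidic, non-nucleophilic medium and arrives at 14.

**Further compounds**
F1 | step 2 | ethyl 3,6-bis[4-(benzyloxy)phenyl]-4,5-dioxohex-2-enoate (E/Z mixture) | CCOC(=O)C=C(c1ccc(OCc2ccccc2)cc1)C(=O)C(=O)Cc1ccc(OCc2ccccc2)cc1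
F2 | step 3 | dilithium 1,4-bis[4-(benzyloxy)phenyl]buta-1,3-diene-2,3-diolate | [Li+].[Li+].[O-]C(=Cc1ccc(OCc2ccccc2)cc1)C([O-])=Cc1ccc(OCc2ccccc2)cc1
F3 | step 3 | methyl 3,6-bis[4-(benzyloxy)phenyl]-4,5-dioxohexanoate (racemic) | COC(=O)CC(c1ccc(OCc2ccccc2)cc1)C(=O)C(=O)Cc1ccc(OCc2ccccc2)cc1
F4 | step 3 | 3,6-bis[4-(benzyloxy)phenyl]benzene-1,2,4-triol | Oc1cc(-c2ccc(OCc3ccccc3)cc2)c(O)c(O)c1-c1ccc(OCc2ccccc2)cc1
F5 | step 5 | 2-hydroxy-3,6-bis(4-hydroxyphenyl)-1,4-benzoquinone | OC1=C(c2ccc(O)cc2)C(=O)C=C(c2ccc(O)cc2)C1=O
F6 | step 5 | 2-(tert-butyldimethylsilyloxy)-3,6-bis[4-(tert-butyldimethylsilyloxy)phenyl]-1,4-benzoquinone | CC(C)(C)[Si](C)(C)OC1=C(c2ccc(O[Si](C)(C)C(C)(C)C)cc2)C(=O)C=C(c2ccc(O[Si](C)(C)C(C)(C)C)cc2)C1=O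
F7 | step 5 | 3,6-bis[4-(tert-butyldimethylsilyloxy)phenyl]-2-hydroxy-1,4-benzoquinone | OC1=C(c2ccc(O[Si](C)(C)C(C)(C)C)cc2)C(=O)C=C(c2ccc(O[Si](C)(C)C(C)(C)C)cc2)C1=O
F8 | step 5 | 2-acetoxy-3,6-bis[4-(tert-butyldimethylsilyloxy)phenyl]-1,4-benzoquinone | CC(=O)OC1=C(c2ccc(O[Si](C)(C)C(C)(C)C)cc2)C(=O)C=C(c2ccc(O[Si](C)(C)C(C)(C)C)cc2)C1=O
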